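**Retrosynthetic overview**

- Target 18 comes from protected chalcone 17 by one acid methanolysis that removes three aryl MOM ethers and the tertiary TES ether.
- The strategy rests on the ketone carbon, which is bonded only to ring-A carbon C1' and to Cα of the E-configured Cα=Cβ bond leading to ring B. Both bonds are cut at once, giving aryl iodide 11, carbon monoxide 16 and E-alkenylboronate 15.
- 11 comes from C4 lithiation/iodination of 9, which comes from C2 alkylation of lithiated 1,3-bis(methoxymethoxy)benzene (from resorcinol) with iodide 5, made from (R)-linalool; the linalool C3 center is the only stereocenter of the target.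
- 15 comes from hydroboration of alkyne 14, made from 4-hydroxybenzaldehyde.
- No ring is formed at any stage; rings A and B are bought as resorcinol and 4-hydroxybenzaldehyde.

Key step: step 10

Assumption: (R)-(−)-linalool is bought in high enantiomeric purity; no step breaks a bond to its C3 center, so the enantiopurity of the target should equal that of the linalool used.

**Route**

Step 1
Reactants: 1 (R)-linalool
Product: 3 (3R)-3,7-dimethyloct-6-ene-1,3-diol, via B-alkyl-9-BBN adduct 2 (not isolated)
Conditions: 9-BBN (2.2 equiv), THF, 0 °C → rt; then 3 M NaOH, 30% H2O2, 0 °C → rt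
Reagents that add atoms: hydrogen peroxide, OO
Why: Brown hydroboration–oxidation, in which the bulky 9-BBN should add to the terminal carbon of the monosubstituted vinyl group far faster than to the trisubstituted C6=C7 alkene (the excess covers any borane consumed by the tertiary hydroxyl), while the C3 stereocenter is not touched.

Step 2
Reactants: 3 (3R)-3,7-dimethyloct-6-ene-1,3-diol
Product: 4 (3R)-1-iodo-3,7-dimethyloct-6-en-3-ol
Conditions: I2, PPh3, imidazole, CH2Cl2, 0 °C → rt
Reagents that add atoms: iodine, II
Why: Appel-type (Garegg–Samuelsson) iodination, in which only the primary alkoxyphosphonium ion can be displaced by iodide in an SN2 step, so the hindered tertiary alcohol should remain free.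

Step 3
Reactants: 4 (3R)-1-iodo-3,7-dimethyloct-6-en-3-ol
Product: 5 triethyl{[(3R)-1-iodo-3,7-dimethyloct-6-en-3-yl]oxy}silane
Conditions: TESOTf, 2,6-lutidine, CH2Cl2, −78 → 0 °C
Reagents that add atoms: triethylsilyl trifluoromethanesulfonate, CC[Si](CC)(CC)OS(=O)(=O)C(F)(F)F
Why: Silylation of a tertiary alcohol with a silyl triflate and a hindered, non-nucleophilic pyridine base, which should leave the primary iodide intact and mask the hydroxyl against the organolithium steps that follow.

Step 4
Reactants: 6 resorcinol
Product: 7 1,3-bis(methoxymethoxy)benzene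
Conditions: MOMCl, i-Pr2NEt, CH2Cl2, 0 °C → rt
Reagents that add atoms: chloromethyl methyl ether, COCCl
Why: Double O-alkylation of the phenols (Williamson-type acetal ether formation), giving MOM ethers that serve later both as ortho-directing groups and as acid-labile protection.

Step 5
Reactants: 7 1,3-bis(methoxymethoxy)benzene; 5 triethyl{[(3R)-1-iodo-3,7-dimethyloct-6-en-3-yl]oxy}silane
Product: 9 {[(3R)-1-[2,6-bis(methoxymethoxy)phenyl]-3,7-dimethyloct-6-en-3-yl]oxy}triethylsilane, via 2-lithio-1,3-bis(methoxymethoxy)benzene 8 (not isolated)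
Conditions: 7 (1.3 equiv), n-BuLi (1.25 equiv), THF, 0 °C → rt; then 5 (1.0 equiv), THF/DMPU, −78 °C → rt
Reagents that add atoms: none
Why: Directed ortho-metalation at C2, the position flanked by both MOM ethers, followed by SN2 alkylation of the aryllithium with the primary iodide, whose branching sits at the γ-carbon and so should not block substitution; the stereocenter is a spectator.

Step 6
Reactants: 9 {[(3R)-1-[2,6-bis(methoxymethoxy)phenyl]-3,7-dimethyloct-6-en-3-yl]oxy}triethylsilane
Product: 11 {[(3R)-1-[3-iodo-2,6-bis(methoxymethoxy)phenyl]-3,7-dimethyloct-6-en-3-yl]oxy}triethylsilane, via C4-lithiated arene 10 (not isolated)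
Conditions: n-BuLi (1.3 equiv), TMEDA, THF, 0 °C; then I2 (1.4 equiv), THF, −78 → 0 °C; Na2S2O3 work-up
Reagents that add atoms: iodine, II
Why: Second directed ortho-metalation, which can only occur at C4 (equivalent to C6), the sole ring position ortho to a MOM ether, followed by iodinolysis of the C–Li bond; this is chosen over electrophilic iodination because an iodonium source would also attack the trisubstituted alkene.

Step 7
Reactants: 12 4-hydroxybenzaldehyde
Product: 13 4-(methoxymethoxy)benzaldehyde
Conditions: MOMCl, i-Pr2NEt, CH2Cl2, 0 °C → rt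
Reagents that add atoms: chloromethyl methyl ether, COCCl
Why: O-alkylation of the phenol to its MOM ether, so that all three phenols of the target carry the same acid-labile group.

Step 8
Reactants: 13 4-(methoxymethoxy)benzaldehyde
Product: 14 1-ethynyl-4-(methoxymethoxy)benzene
Conditions: dimethyl (1-diazo-2-oxopropyl)phosphonate, K2CO3, MeOH, 0 °C → rt
Reagents that add atoms: dimethyl (1-diazo-2-oxopropyl)phosphonate, COP(=O)(OC)C(=[N+]=[N-])C(C)=O
Why: Ohira–Bestmann modification of the Seyferth–Gilbert homologation, which should convert the non-enolizable aryl aldehyde to the terminal alkyne under mild carbonate conditions that leave the MOM ether alone.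

Step 9
Reactants: 14 1-ethynyl-4-(methoxymethoxy)benzene
Product: 15 (E)-2-{2-[4-(methoxymethoxy)phenyl]ethenyl}-4,4,5,5-tetramethyl-1,3,2-dioxaborolane
Conditions: pinacolborane (1.3 equiv), Cp2Zr(H)Cl (5 mol %), Et3N (10 mol %), neat, 60 °C
Reagents that add atoms: pinacolborane, CC1(C)OBOC1(C)C
Why: Zirconium-catalysed hydroboration of a terminal alkyne, a syn addition that places boron on the terminal carbon and should therefore give only the E-alkenylboronate.

Step 10
Reactants: 11 {[(3R)-1-[3-iodo-2,6-bis(methoxymethoxy)phenyl]-3,7-dimethyloct-6-en-3-yl]oxy}triethylsilane; 16 carbon monoxide; 15 (E)-2-{2-[4-(methoxymethoxy)phenyl]ethenyl}-4,4,5,5-tetramethyl-1,3,2-dioxaborolane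
Product: 17 (E)-1-{2,4-bis(methoxymethoxy)-3-[(3R)-3,7-dimethyl-3-(triethylsilyloxy)oct-6-en-1-yl]phenyl}-3-[4-(methoxymethoxy)phenyl]prop-2-en-1-one
Conditions: PdCl2(PPh3)2 (5 mol %), K2CO3 (3 equiv), H2O (5 equiv), CO (1 atm), anisole, 80 °C; 15 (1.2 equiv) added slowly
Reagents that add atoms: none
Why: Carbonylative Suzuki–Miyaura coupling, a known reaction type for aryl iodides and organoboron reagents: zerovalent palladium formed in situ from PdCl2(PPh3)2 inserts into the C–I bond of 11, CO migrates into the aryl–palladium bond to give an aroyl complex of divalent palladium, the alkenyl group of the base-activated boronate 15 is transferred, and reductive elimination releases enone 17 with the C1'–C(=O) and C(=O)–Cα bonds both newly formed. No ring closes and no stereocenter forms; the side-chain stereocenter is remote and untouched. The E geometry of Cα=Cβ is that of the boronate, because transmetalation and reductive elimination proceed with retention at the sp2 carbon. The selectivity required is CO insertion ahead of transmetalation (ketone instead of the directly coupled stilbene); the electron-rich aryl–palladium bond next to the ortho MOM ether should take up CO quickly while the pinacol boronate transmetalates slowly, and a CO-saturated solution with slow addition of 15 reinforces this. Flavanone closure and aldol-type scrambling are excluded because no enolate is generated and the ortho oxygen is still a MOM ether.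

Step 11
Reactants: 17 (E)-1-{2,4-bis(methoxymethoxy)-3-[(3R)-3,7-dimethyl-3-(triethylsilyloxy)oct-6-en-1-yl]phenyl}-3-[4-(methoxymethoxy)phenyl]prop-2-en-1-one
Product: 18 (E)-1-{2,4-dihydroxy-3-[(3R)-3-hydroxy-3,7-dimethyloct-6-en-1-yl]phenyl}-3-(4-hydroxyphenyl)prop-2-en-1-one
Conditions: HCl (1.25 M in MeOH, diluted to about 0.5 M), MeOH, 0 °C → rt, monitored and quenched with NaHCO3 as soon as the last MOM ether is gone
Reagents that add atoms: none
Why: Acid-catalysed acetal exchange of the three aryl MOM ethers and methanolysis of the TES ether in one operation, run dilute and at or below room temperature so that the non-allylic tertiary alcohol, the trisubstituted alkene and the 2'-hydroxy enone should survive.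

**Compound list**

1 | (R)-linalool, (3R)-3,7-dimethylocta-1,6-dien-3-ol | CC(C)=CCC[C@@](C)(O)C=C | starting material
2 | B-alkyl-9-BBN adduct, 9-[(3S)-3-hydroxy-3,7-dimethyloct-6-en-1-yl]-9-borabicyclo[3.3.1]nonane (geometry as in 1; the descriptor changes only because boron lowers the CIP rank of the C1–C2 arm) | CC(C)=CCC[C@@](C)(O)CCB1C2CCCC1CCC2 | intermediate (not isolated)
3 | (3R)-3,7-dimethyloct-6-ene-1,3-diol | CC(C)=CCC[C@@](C)(O)CCO | intermediate
4 | (3R)-1-iodo-3,7-dimethyloct-6-en-3-ol | CC(C)=CCC[C@@](C)(O)CCI | intermediate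
5 | triethyl{[(3R)-1-iodo-3,7-dimethyloct-6-en-3-yl]oxy}silane | CC(C)=CCC[C@@](C)(O[Si](CC)(CC)CC)CCI | intermediate
6 | resorcinol | Oc1cccc(O)c1 | starting material
7 | 1,3-bis(methoxymethoxy)benzene | COCOc1cccc(OCOC)c1 | intermediate
8 | 2-lithio-1,3-bis(methoxymethoxy)benzene | [Li]c1c(OCOC)cccc1OCOC | intermediate (not isolated)
9 | {[(3R)-1-[2,6-bis(methoxymethoxy)phenyl]-3,7-dimethyloct-6-en-3-yl]oxy}triethylsilane | CC(C)=CCC[C@@](C)(O[Si](CC)(CC)CC)CCc1c(OCOC)cccc1OCOC | intermediate
10 | C4-lithiated arene, {[(3R)-1-[3-lithio-2,6-bis(methoxymethoxy)phenyl]-3,7-dimethyloct-6-en-3-yl]oxy}triethylsilane | CC(C)=CCC[C@@](C)(O[Si](CC)(CC)CC)CCc1c(OCOC)ccc([Li])c1OCOC | intermediate (not isolated)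
11 | {[(3R)-1-[3-iodo-2,6-bis(methoxymethoxy)phenyl]-3,7-dimethyloct-6-en-3-yl]oxy}triethylsilane | CC(C)=CCC[C@@](C)(O[Si](CC)(CC)CC)CCc1c(OCOC)ccc(I)c1OCOC | intermediate
12 | 4-hydroxybenzaldehyde | O=Cc1ccc(O)cc1 | starting material
13 | 4-(methoxymethoxy)benzaldehyde | COCOc1ccc(C=O)cc1 | intermediate
14 | 1-ethynyl-4-(methoxymethoxy)benzene | COCOc1ccc(C#C)cc1 | intermediate
15 | (E)-2-{2-[4-(methoxymethoxy)phenyl]ethenyl}-4,4,5,5-tetramethyl-1,3,2-dioxaborolane | COCOc1ccc(/C=C/B2OC(C)(C)C(C)(C)O2)cc1 | intermediate
16 | carbon monoxide | [C-]#[O+] | starting material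
17 | (E)-1-{2,4-bis(methoxymethoxy)-3-[(3R)-3,7-dimethyl-3-(triethylsilyloxy)oct-6-en-1-yl]phenyl}-3-[4-(methoxymethoxy)phenyl]prop-2-en-1-one | CC(C)=CCC[C@@](C)(O[Si](CC)(CC)CC)CCc1c(OCOC)ccc(C(=O)/C=C/c2ccc(OCOC)cc2)c1OCOC | intermediate
18 | (E)-1-{2,4-dihydroxy-3-[(3R)-3-hydroxy-3,7-dimethyloct-6-en-1-yl]phenyl}-3-(4-hydroxyphenyl)prop-2-en-1-one | CC(C)=CCC[C@@](C)(O)CCc1c(O)ccc(C(=O)/C=C/c2ccc(O)cc2)c1O | target

**Step count**

Total: 11 steps. Longest linear sequence: 7 steps (steps 1, 2, 3, 5, 6, 10, 11).

**Steps most likely to fail, with fallbacks**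

Step 10. Transmetalation may outrun CO insertion and give the directly coupled stilbene, or the alkenylboronate may be lost by protodeboronation before the aroyl–palladium species is formed. The fallback sets out from arene 9 and aldehyde 13 and comes back to the route at 17. Aldehyde 13 is treated with diethyl {2-[methoxy(methyl)amino]-2-oxoethyl}phosphonate and NaH in THF (Horner–Wadsworth–Emmons olefination), which should give the Weinreb amide (E)-N-methoxy-N-methyl-3-[4-(methoxymethoxy)phenyl]prop-2-enamide F1. Arene 9 is lithiated at C4 exactly as in step 6 to give 10, and this aryllithium is added to F1 in THF at −78 °C. The chelated tetrahedral adduct should collapse on aqueous work-up to protected chalcone 17 (Weinreb ketone synthesis, 1,2-addition). The carbonyl carbon then arrives attached to Cα and only the C1'–C(=O) bond is made.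

Step 5. The basic aryllithium may dehydroiodinate the primary iodide (E2) instead of substituting it, returning the silylated vinyl compound. The fallback sets out from 7 and 5 and comes back at 9 with the polarity of the two partners reversed. Arene 7 is lithiated to 8 as before and quenched with I2 to give 2-iodo-1,3-bis(methoxymethoxy)benzene F2. Iodide 5 is converted with Zn dust and LiCl in THF into [(3R)-3,7-dimethyl-3-(triethylsilyloxy)oct-6-en-1-yl]zinc iodide F3. Negishi coupling of F3 with F2 under Pd(OAc)2 and SPhos in THF at rt to 50 °C should give 9. The weakly basic alkylzinc reagent cannot cause elimination.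

Step 11. Protic acid may ionize the tertiary alcohol or protonate the trisubstituted alkene, with ether ring closure onto a neighbouring phenol or onto the side-chain hydroxyl, or it may promote oxa-Michael closure of the 2'-hydroxy enone to a flavanone. The fallback sets out from 17 and comes back at 18 in two non-protic stages. TMSOTf and 2,2'-bipyridyl in CH2Cl2 at 0 °C → rt should exchange the three aryl MOM ethers for trimethylsilyl ethers, giving (E)-1-{3-[(3R)-3,7-dimethyl-3-(triethylsilyloxy)oct-6-en-1-yl]-2,4-bis(trimethylsilyloxy)phenyl}-3-[4-(trimethylsilyloxy)phenyl]prop-2-en-1-one F4. Addition of water hydrolyses these to (E)-1-{2,4-dihydroxy-3-[(3R)-3,7-dimethyl-3-(triethylsilyloxy)oct-6-en-1-yl]phenyl}-3-(4-hydroxyphenyl)prop-2-en-1-one F5. HF·pyridine buffered with pyridine in THF at 0 °C then removes the tertiary TES ether to give 18.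

**Further compounds**

F1 | step 10 | (E)-N-methoxy-N-methyl-3-[4-(methoxymethoxy)phenyl]prop-2-enamide | COCOc1ccc(/C=C/C(=O)N(C)OC)cc1
F2 | step 5 | 2-iodo-1,3-bis(methoxymethoxy)benzene | COCOc1cccc(OCOC)c1I
F3 | step 5 | [(3R)-3,7-dimethyl-3-(triethylsilyloxy)oct-6-en-1-yl]zinc iodide | CC(C)=CCC[C@@](C)(O[Si](CC)(CC)CC)CC[Zn]I
F4 | step 11 | (E)-1-{3-[(3R)-3,7-dimethyl-3-(triethylsilyloxy)oct-6-en-1-yl]-2,4-bis(trimethylsilyloxy)phenyl}-3-[4-(trimethylsilyloxy)phenyl]prop-2-en-1-one | CC(C)=CCC[C@@](C)(O[Si](CC)(CC)CC)CCc1c(O[Si](C)(C)C)ccc(C(=O)/C=C/c2ccc(O[Si](C)(C)C)cc2)c1O[Si](C)(C)C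
F5 | step 11 | (E)-1-{2,4-dihydroxy-3-[(3R)-3,7-dimethyl-3-(triethylsilyloxy)oct-6-en-1-yl]phenyl}-3-(4-hydroxyphenyl)prop-2-en-1-one | CC(C)=CCC[C@@](C)(O[Si](CC)(CC)CC)CCc1c(O)ccc(C(=O)/C=C/c2ccc(O)cc2)c1O
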